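Side-chain numbering used throughout: C1 = benzylic CH2, C2 = ketone carbon, C3–C12 = methylenes, C13 = CH2OH (oxygen O-13). The target is taken back to macrolactone 12, in which the aryl carboxyl carbon is esterified by O-13; hydroxide opens it in the last step and frees acid and alcohol together, so neither needs a protecting group.
Feature that makes the key step possible: the carboxyl group on the arene and O-13 can be tied as an ester, which makes the target the seco acid of a benzo-fused 17-membered keto-lactone (ring atoms: ester C, O-13, C13 down to C1, and the two arene carbons carrying carboxyl and side chain). In that ring C7–C8 lies between a hept-6-enoyl arm (C2–C7) and a hept-6-enyl arm (C8–C13).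
C7–C8 is made by ring-closing metathesis of diene ester 8 with hydrogenation in the same flask; C1–C2 by acylation of the laterally lithiated toluate ester 3 with Weinreb amide 5; the ester tether by Mitsunobu esterification of acid 1 with hept-6-en-1-ol 2.
Ring order: the benzene ring is bought; the only ring formed is the temporary 17-membered lactone (step 4), kept through the ortho-demethylation (step 5) and opened in step 6.

Key step: step 4

Remark: the ring closure is expected to give 9 as an E/Z mixture (E drawn); both isomers give 10 on hydrogenation, so the geometry needs no control.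
Remark: 1, 2 and 4 are taken as commercial, and LDA is used as a commercial solution.

Step 1
Reactants: 1 2,4-dimethoxy-6-methylbenzoic acid; 2 hept-6-en-1-ol
Product: 3 hept-6-en-1-yl 2,4-dimethoxy-6-methylbenzoate
Conditions: PPh3, DIAD, THF, 0 °C → rt
Reagents that add atoms: none
Why: Mitsunobu esterification activates the primary alcohol instead of the hindered 2,6-disubstituted carboxyl group, so the carboxylate only has to attack the unhindered primary carbon of the alkoxyphosphonium ion (SN2), and the alkene and aryl ethers are inert.

Step 2
Reactants: 4 hept-6-enoic acid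
Product: 5 N-methoxy-N-methylhept-6-enamide
Conditions: MeNHOMe·HCl, EDC·HCl, N-methylmorpholine, DMAP (cat.), CH2Cl2, 0 °C → rt
Reagents that add atoms: N,O-dimethylhydroxylamine hydrochloride, CNOC.Cl
Why: Carbodiimide-mediated amide coupling of an unhindered aliphatic acid with N,O-dimethylhydroxylamine (Weinreb amide formation), under which the terminal alkene is inert.

Step 3
Reactants: 3 hept-6-en-1-yl 2,4-dimethoxy-6-methylbenzoate; 5 N-methoxy-N-methylhept-6-enamide
Product: 8 hept-6-en-1-yl 2,4-dimethoxy-6-(2-oxooct-7-en-1-yl)benzoate, via lithiated toluate ester 6 (not isolated), via lithium hemiaminal adduct 7 (not isolated)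
Conditions: LDA (2.0 equiv), THF, −78 °C; then 5, −78 °C; AcOH quench at −78 °C
Reagents that add atoms: none
Why: Lateral lithiation of an ortho-toluate ester by LDA gives the ester-stabilised benzylic anion 6, which is acylated by the Weinreb amide (toluate acylation); the chelated adduct 7 should hold until the cold acidic quench, which prevents over-addition and keeps a ketone enolate from closing onto the ester.

Step 4
Reactants: 8 hept-6-en-1-yl 2,4-dimethoxy-6-(2-oxooct-7-en-1-yl)benzoate
Product: 10 lactone of 2,4-dimethoxy-6-(13-hydroxy-2-oxotridecyl)benzoic acid (saturated 17-membered keto-lactone), via unsaturated macrolactone 9 (not isolated)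
Conditions: (H2IMes)(PCy3)Cl2Ru=CHPh (5 mol %), toluene (1 mM), 80 °C; then 10% Pd/C, H2 (1 atm), rt, same flask
Reagents that add atoms: none
Why: Ring-closing olefin metathesis by the metallacyclobutane mechanism: the Ru carbene loads onto one terminal olefin, forms a ruthenacyclobutane with the other and extrudes ethene, whose loss drives the closure, and the Pd/C added afterwards saturates C7=C8 so that either alkene geometry gives the same product. The closest known reaction types are RCM macrocyclisations of resorcylate ester dienes to benzo-fused macrolactones and one-pot RCM–hydrogenation sequences to saturated macrocycles. The ring closed is the 17-membered lactone (ester C, O-13, C13 to C1 and the two arene carbons), and it closes by macrocyclic RCM at C7=C8 under high dilution. No stereocentre is formed. The selectivity needed is ring closure over intermolecular (acyclic diene) metathesis; it is secured by the ester tether, which holds the two unhindered monosubstituted olefins in one molecule, and by the 1 mM concentration, while both olefins lie at least five atoms from ketone and ester so that no deactivating chelate forms. In the hydrogenation only the isolated disubstituted alkene should react at 1 atm and room temperature, the non-conjugated ketone, the aryl ester and the arene being inert.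

Step 5
Reactants: 10 lactone of 2,4-dimethoxy-6-(13-hydroxy-2-oxotridecyl)benzoic acid
Product: 12 lactone of 2-hydroxy-6-(13-hydroxy-2-oxotridecyl)-4-methoxybenzoic acid, via aryl dichloroborinate 11 (not isolated)
Conditions: BCl3 (1.5 equiv), CH2Cl2, −78 → 0 °C; H2O work-up
Reagents that add atoms: none
Why: BCl3 binds the ester carbonyl and the ortho methoxy oxygen in a six-membered chelate and chloride then removes that methyl group (chelation-controlled ortho-demethylation of an o-methoxy aryl ester), while the para methoxy group, the lactone and the ketone should be left alone at low temperature.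

Step 6
Reactants: 12 lactone of 2-hydroxy-6-(13-hydroxy-2-oxotridecyl)-4-methoxybenzoic acid
Product: 15 2-hydroxy-6-(13-hydroxy-2-oxotridecyl)-4-methoxybenzoic acid (target), via isocoumarin potassium phenoxide 13 (not isolated), via dipotassium salt 14 (not isolated)
Conditions: KOH (aq, excess), 1,4-dioxane/H2O, 60 °C; then 1 M HCl to pH 3, 0 °C
Reagents that add atoms: potassium hydroxide (aqueous), [K+].[OH-]
Why: The hindered macrolactone is opened with neighbouring-group help, the C2 enolate oxygen attacking the ester carbonyl through a six-membered transition state to release O-13 and give the enol lactone 13, which hydroxide hydrolyses to the keto-acid salt 14 (ester saponification through isocoumarin hydrolysis); cold acidification should free the acid without re-lactonisation.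

Compound list
1 | 2,4-dimethoxy-6-methylbenzoic acid | COc1cc(OC)c(C(=O)O)c(C)c1 | starting material
2 | hept-6-en-1-ol | C=CCCCCCO | starting material
3 | hept-6-en-1-yl 2,4-dimethoxy-6-methylbenzoate | COc1cc(OC)c(C(=O)OCCCCCC=C)c(C)c1 | intermediate
4 | hept-6-enoic acid | C=CCCCCC(=O)O | starting material
5 | N-methoxy-N-methylhept-6-enamide | C=CCCCCC(=O)N(C)OC | intermediate
6 | lithiated toluate ester: benzylic lithium derivative of 3 (not isolated) | [Li]Cc1cc(OC)cc(OC)c1C(=O)OCCCCCC=C | intermediate
7 | lithium hemiaminal adduct of 6 with 5 (not isolated) | [Li]OC(CCCCC=C)(Cc1cc(OC)cc(OC)c1C(=O)OCCCCCC=C)N(C)OC | intermediate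
8 | hept-6-en-1-yl 2,4-dimethoxy-6-(2-oxooct-7-en-1-yl)benzoate | COc1cc(OC)c(C(=O)OCCCCCC=C)c(CC(=O)CCCCC=C)c1 | intermediate
9 | unsaturated macrolactone: lactone of 6-(13-hydroxy-2-oxotridec-7-en-1-yl)-2,4-dimethoxybenzoic acid, 17-membered ring, E drawn, E/Z mixture expected (not isolated) | COc1cc(OC)c2C(=O)OCCCCC/C=C/CCCCC(=O)Cc2c1 | intermediate
10 | lactone of 2,4-dimethoxy-6-(13-hydroxy-2-oxotridecyl)benzoic acid (carboxyl esterified by O-13, 17-membered ring) | COc1cc(OC)c2C(=O)OCCCCCCCCCCCC(=O)Cc2c1 | intermediate
11 | aryl dichloroborinate: O-dichloroboryl derivative of 12 (not isolated) | COc1cc(OB(Cl)Cl)c2C(=O)OCCCCCCCCCCCC(=O)Cc2c1 | intermediate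
12 | lactone of 2-hydroxy-6-(13-hydroxy-2-oxotridecyl)-4-methoxybenzoic acid (17-membered ring, free phenol) | COc1cc(O)c2C(=O)OCCCCCCCCCCCC(=O)Cc2c1 | intermediate
13 | potassium 3-(11-hydroxyundecyl)-6-methoxy-1-oxo-1H-isochromen-8-olate (not isolated) | [K+].COc1cc([O-])c2C(=O)OC(CCCCCCCCCCCO)=Cc2c1 | intermediate
14 | dipotassium 2-(13-hydroxy-2-oxotridecyl)-4-methoxy-6-oxidobenzoate (not isolated) | [K+].[K+].COc1cc([O-])c(C(=O)[O-])c(CC(=O)CCCCCCCCCCCO)c1 | intermediate
15 | 2-hydroxy-6-(13-hydroxy-2-oxotridecyl)-4-methoxybenzoic acid | COc1cc(O)c(C(=O)O)c(CC(=O)CCCCCCCCCCCO)c1 | target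

Total step count: 6. Longest linear sequence: 5 steps (steps 1, 3, 4, 5, 6); step 2 is a one-step side branch.

Steps most likely to fail

1. Step 4. Closure of the 17-membered ring may be outpaced by intermolecular metathesis (oligomer formation). Ru-hydride species formed at 80 °C may also migrate the terminal double bonds before closure, which would delete CH2 units and give ring-contracted lactones. The fallback sets out from 3 and 5 and returns at 10. C7=C8 is made intermolecularly by cross-metathesis of 3 with an excess of 5 (same Ru catalyst, CH2Cl2, 40 °C), where both partners are unhindered terminal olefins and surplus 5 is recoverable. This should give 12-[methoxy(methyl)amino]-12-oxododec-6-en-1-yl 2,4-dimethoxy-6-methylbenzoate F1, and hydrogenation (H2, Pd/C, EtOAc) should give 12-[methoxy(methyl)amino]-12-oxododecyl 2,4-dimethoxy-6-methylbenzoate F2. The ring is then closed at C1–C2 instead: slow addition of F2 to LDA in THF at −78 °C under high dilution (0.5 mM or less) forms the lateral lithio derivative of F2 F3. F3 should attack its own Weinreb amide to give the cyclic lithium hemiaminal adduct F4, and a cold acetic acid quench should deliver 10.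

2. Step 3. The lateral anion 6 may attack the ester carbonyl of a second molecule of 3 (self-condensation). If adduct 7 collapses early, the ketone enolate may close onto the ester and expel the heptenyl tether. The fallback sets out from 1 and 5 and returns at 8; it acylates before the tether is installed, so no electrophilic ester is present. Double deprotonation of 1 with LDA (2.2 equiv, THF, −78 → 0 °C) should give the dilithio derivative of 1 F5 (lithium carboxylate and benzylic lithium). Addition of 5 at −78 °C should give the dilithium hemiaminal adduct F6 and, after mild acidic work-up, 2,4-dimethoxy-6-(2-oxooct-7-en-1-yl)benzoic acid F7. Mitsunobu esterification of F7 with 2 (PPh3, DIAD, THF) then gives 8.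

3. Step 6. In base the phenol is ionised, which deactivates the hindered aryl ester, so opening depends on attack by the ketone enolate oxygen. Under hot hydroxide the C3 enolate may instead acylate on carbon (intramolecular Claisen closure towards a naphthalenediol). On acidification the keto acid may dehydrate back to the enol lactone. The fallback sets out from 12 and returns at 13; the tether is unlocked under acid instead of base. TsOH·H2O (cat.) in toluene at 90 °C should transfer the acyl group from O-13 to the enol oxygen of C2 and give 8-hydroxy-3-(11-hydroxyundecyl)-6-methoxy-1H-isochromen-1-one F8, which can be purified. Dilute aqueous KOH at room temperature then converts it into 13 and on to 14, and the acid 15 is set free at 0 °C with a citric acid or NaH2PO4 buffer (pH about 4) instead of mineral acid.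

Further compounds
F1 | step 4 | 12-[methoxy(methyl)amino]-12-oxododec-6-en-1-yl 2,4-dimethoxy-6-methylbenzoate (E drawn, E/Z mixture expected) | COc1cc(OC)c(C(=O)OCCCCC/C=C/CCCCC(=O)N(C)OC)c(C)c1
F2 | step 4 | 12-[methoxy(methyl)amino]-12-oxododecyl 2,4-dimethoxy-6-methylbenzoate | COc1cc(OC)c(C(=O)OCCCCCCCCCCCC(=O)N(C)OC)c(C)c1
F3 | step 4 | lateral lithio derivative of F2 | [Li]Cc1cc(OC)cc(OC)c1C(=O)OCCCCCCCCCCCC(=O)N(C)OC
F4 | step 4 | cyclic lithium hemiaminal adduct (17-membered ring, C2 bearing OLi and N(OMe)Me) | COc1cc(OC)c2C(=O)OCCCCCCCCCCCC(O[Li])(N(C)OC)Cc2c1
F5 | step 3 | dilithio derivative of 1 (lithium carboxylate, benzylic lithium) | [Li]Cc1cc(OC)cc(OC)c1C(=O)O[Li]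
F6 | step 3 | dilithium hemiaminal adduct of F5 with 5 | [Li]OC(CCCCC=C)(Cc1cc(OC)cc(OC)c1C(=O)O[Li])N(C)OC
F7 | step 3 | 2,4-dimethoxy-6-(2-oxooct-7-en-1-yl)benzoic acid | COc1cc(OC)c(C(=O)O)c(CC(=O)CCCCC=C)c1
F8 | step 6 | 8-hydroxy-3-(11-hydroxyundecyl)-6-methoxy-1H-isochromen-1-one | COc1cc(O)c2C(=O)OC(CCCCCCCCCCCO)=Cc2c1
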